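**Assumptions:** The SMILES encodes (2R)-chroman, (9'R)-carbinol and 3'E,7'E olefins; I planned for exactly that. Catalysts, ligands, bases and reagents that contribute only hydrogen (9-BBN, Red-Al, TBAF) appear in the conditions and are not numbered.

## Retrosynthetic overview

1. Target ⇐ global desilylation ⇐ B-alkyl Suzuki coupling (C2'–C3') of the borane from (S)-2-vinylchroman 14 with (E)-vinyl iodide 27.
2. 27 ⇐ enal 20 by a new chiral-phosphoric-acid-catalysed "linear" prenylboration with the reverse-prenyl boronate 24, which forms C9'–C10' and sets 9'R.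
3. 20 ⇐ pent-4-yn-1-ol by carboalumination/iodination, oxidation and E-selective Wittig.
4. 14 ⇐ Z-allylic carbonate 13 by Pd-catalysed asymmetric allylic etherification, which closes the only ring formed (the pyran of the chroman) and sets the C2 quaternary centre.
5. 13 ⇐ methylhydroquinone by mono-silylation, ortho-formylation, methylenation, hydroboration/Suzuki with (Z)-3-iodobut-2-en-1-ol, and carbonate formation. The arene is purchased; the pyran ring is closed before fragment union.

## Route

### Chroman fragment

**Step 1**
Reactants: 1 methylhydroquinone; 2 triisopropylsilyl chloride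
Product: 3 2-methyl-4-[(triisopropylsilyl)oxy]phenol
Conditions: TIPSCl (1.0 equiv), imidazole, DMF, 0 °C
Reagents that add atoms: TIPSCl (2), CC(C)[Si](Cl)(C(C)C)C(C)C
Why: Selective mono-silylation: the bulky silyl chloride reacts faster at the OH that has no ortho methyl, and the minor regioisomer and bis-ether are removed by chromatography.

**Step 2**
Reactants: 3; 4 paraformaldehyde
Product: 5 2-hydroxy-3-methyl-5-[(triisopropylsilyl)oxy]benzaldehyde
Conditions: MgCl2, Et3N, (CH2O)n, MeCN, reflux
Reagents that add atoms: formaldehyde (4), C=O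
Why: Magnesium-phenoxide-directed ortho-formylation (Casnati–Skattebøl) can only occur at the single free ortho position.

**Step 3**
Reactants: 5; 6 methyltriphenylphosphonium bromide
Product: 7 2-ethenyl-6-methyl-4-[(triisopropylsilyl)oxy]phenol
Conditions: Ph3PCH3Br (2.5 equiv), KOtBu (2.4 equiv), THF, 0 °C → rt
Reagents that add atoms: methyltriphenylphosphonium bromide (6), C[P+](c1ccccc1)(c1ccccc1)c1ccccc1.[Br-]
Why: Wittig methylenation of the salicylaldehyde; the extra ylide absorbs the phenolic proton and the aryl TIPS ether is inert.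

**Step 4**
Reactants: 8 but-2-yn-1-ol; 9 iodine
Product: 10 (Z)-3-iodobut-2-en-1-ol
Conditions: Red-Al, THF, 0 °C → rt; then I2, −78 → 0 °C
Reagents that add atoms: iodine (9), II
Why: Hydroxyl-directed trans-hydroalumination places Al on C3 cis to CH2O, and iodinolysis with retention gives the Z-vinyl iodide only.

**Step 5**
Reactants: 7; 10
Product: 11 2-[(3Z)-5-hydroxy-3-methylpent-3-en-1-yl]-6-methyl-4-[(triisopropylsilyl)oxy]phenol
Conditions: 7, 9-BBN (2.5 equiv), THF, 0 °C → rt; then aq. K3PO4, 10, Pd(dppf)Cl2 (5 mol%), THF/DMF, rt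
Reagents that add atoms: (Z)-3-iodobut-2-en-1-ol (10), C/C(I)=C/CO; 9-BBN contributes only H
Why: Anti-Markovnikov hydroboration of the styrene followed by B-alkyl Suzuki–Miyaura coupling, which retains the vinyl iodide geometry and gives the Z-trisubstituted allylic alcohol as a single isomer; free OH groups are tolerated.

**Step 6**
Reactants: 11; 12 methyl chloroformate
Product: 13 (2Z)-5-{2-hydroxy-3-methyl-5-[(triisopropylsilyl)oxy]phenyl}-3-methylpent-2-en-1-yl methyl carbonate
Conditions: ClCO2Me (1.1 equiv), pyridine, CH2Cl2, −20 → 0 °C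
Reagents that add atoms: methyl chloroformate (12), COC(=O)Cl
Why: Chemoselective acylation of the primary allylic alcohol over the hindered 2,6-dialkylphenol, which is not deprotonated by pyridine.

**Step 7**
Reactants: 13
Product: 14 (2S)-2-ethenyl-2,8-dimethyl-6-[(triisopropylsilyl)oxy]chromane
Conditions: Pd2(dba)3·CHCl3 (2 mol%), (R,R)-DACH-phenyl Trost ligand (6 mol%), AcOH (1 equiv), CH2Cl2, rt
Reagents that add atoms: none
Why: Pd-catalysed asymmetric allylic etherification (Trost AAA): ionisation gives a π-allyl complex and the phenol closes 6-exo onto the substituted terminus, with the chiral ligand pocket selecting one π-allyl diastereomer to set C2. The Z-carbonate/(R,R)-ligand pairing is chosen from memory to give the (S)-product (equivalent to 2R in the target); the sense is checked at this stage and the ligand antipode used if it is reversed.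

### Side-chain fragment

**Step 8**
Reactants: 15 pent-4-yn-1-ol; 16 trimethylaluminium; 9 iodine
Product: 17 (4E)-5-iodo-4-methylpent-4-en-1-ol
Conditions: Me3Al (3 equiv), Cp2ZrCl2 (0.25 equiv), CH2Cl2, 0 °C → rt; then I2, THF, −30 → 0 °C
Reagents that add atoms: trimethylaluminium (16), C[Al](C)C; iodine (9), II
Why: Negishi Zr-catalysed syn-carboalumination adds Me to the internal and Al to the terminal carbon; iodinolysis with retention gives the E-vinyl iodide (future C3'=C4').

**Step 9**
Reactants: 17
Product: 18 (4E)-5-iodo-4-methylpent-4-enal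
Conditions: Dess–Martin periodinane, NaHCO3, CH2Cl2, 0 °C → rt
Reagents that add atoms: none
Why: Mild buffered oxidation of the primary alcohol; the vinyl iodide is untouched.

**Step 10**
Reactants: 18; 19 2-(triphenylphosphoranylidene)propanal
Product: 20 (2E,6E)-7-iodo-2,6-dimethylhepta-2,6-dienal
Conditions: 19 (1.3 equiv), PhMe, 90 °C
Reagents that add atoms: 2-(triphenylphosphoranylidene)propanal (19), CC(C=O)=P(c1ccccc1)(c1ccccc1)c1ccccc1
Why: Wittig reaction of a stabilised α-methyl ylide is under thermodynamic control and gives the (E)-α-methyl enal (future C7'=C8') with high selectivity.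

**Step 11**
Reactants: 21 prenol (3-methylbut-2-en-1-ol); 12 methyl chloroformate
Product: 22 methyl 3-methylbut-2-en-1-yl carbonate
Conditions: ClCO2Me, pyridine, CH2Cl2, 0 °C
Reagents that add atoms: methyl chloroformate (12), COC(=O)Cl
Why: Routine carbonate formation on a primary allylic alcohol.

**Step 12**
Reactants: 22; 23 bis(pinacolato)diboron
Product: 24 4,4,5,5-tetramethyl-2-(2-methylbut-3-en-2-yl)-1,3,2-dioxaborolane (reverse-prenyl Bpin)
Conditions: B2pin2, CuCl/Xantphos (5 mol%), KOtBu (cat.), THF, rt
Reagents that add atoms: bis(pinacolato)diboron (23), CC1(C)OB(OC1(C)C)B1OC(C)(C)C(C)(C)O1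
Why: Copper-boryl γ-selective (SN2') allylic substitution of the carbonate places boron on the tertiary carbon; pinacol allylboronates do not undergo 1,3-borotropic shift, so the tertiary isomer is retained.

**Step 13**
Reactants: 20; 24
Product: 25 (5R,6E,10E)-11-iodo-2,6,10-trimethylundeca-2,6,10-trien-5-ol
Conditions: 24 (1.5 equiv), (R)-TRIP (10 mol%), 4 Å MS, PhMe, −20 °C → rt; triethanolamine work-up
Reagents that add atoms: none beyond reactant 24, C=CC(C)(C)B1OC(C)(C)C(C)(C)O1 (only its C5 unit is retained)
Why: Proposed new method: chiral-phosphoric-acid-catalysed enantioselective linear prenylation of an α-branched enal by allyl-transposing allylboration with the tertiary boronate 24. The P–OH hydrogen-bonds to the pseudo-axial pinacol oxygen (raising boron Lewis acidity) while P=O engages the formyl C–H, organising a closed chair (Zimmerman–Traxler) transition state in which the =CH2 terminus of 24 adds 1,2 to the Re face of the s-trans enal and the C=C shifts to give the CH2CH=CMe2 unit. There is no E/Z issue because the new alkene terminus is gem-dimethyl, the α,α-dimethyl groups slow the uncatalysed background reaction, and the vinyl iodide is inert. The closest known reactions are CPA (TRIP)-catalysed allyl- and crotylboration of aldehydes with pinacol boronates and thermal allylborations with α-substituted allyl-Bpin reagents; (R)-TRIP is chosen by analogy with the Re-face selectivity of allyl-Bpin additions, predicting the 9'R carbinol.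

**Step 14**
Reactants: 25; 26 tert-butyldimethylsilyl chloride
Product: 27 tert-butyl{[(5R,6E,10E)-11-iodo-2,6,10-trimethylundeca-2,6,10-trien-5-yl]oxy}dimethylsilane
Conditions: TBSCl, imidazole, DMAP (cat.), DMF, rt
Reagents that add atoms: TBSCl (26), CC(C)(C)[Si](C)(C)Cl
Why: Standard silylation of the secondary allylic alcohol, which protects C9'–OH and leaves the stereocentre untouched.

### Fragment union and endgame

**Step 15**
Reactants: 14; 27
Product: 28 {[(2R)-2-[(3E,7E,9R)-9-[(tert-butyldimethylsilyl)oxy]-4,8,12-trimethyltrideca-3,7,11-trien-1-yl]-2,8-dimethylchroman-6-yl]oxy}triisopropylsilane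
Conditions: 14 (1.3 equiv), 9-BBN (1.4 equiv), THF, rt → 50 °C; aq. Cs2CO3 quench; then 27 (1.0 equiv), Pd(dppf)Cl2 (10 mol%), AsPh3 (10 mol%), DMF, rt
Reagents that add atoms: none (9-BBN contributes only H)
Why: Anti-Markovnikov hydroboration of the only alkene in 14, then B-alkyl Suzuki–Miyaura coupling with retention of the E-vinyl iodide geometry to form C2'–C3'. Residual B–H is destroyed before 27 is added so its trisubstituted alkenes survive, and neither stereocentre is involved.

**Step 16**
Reactants: 28
Product: 29 sargachromanol C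
Conditions: TBAF (4 equiv), THF, 0 °C → rt, under Ar; aq. NH4Cl work-up
Reagents that add atoms: none
Why: Fluoride cleaves both the aryl TIPS and the allylic TBS ether under non-acidic conditions, so the allylic alcohol and the olefins are preserved; the air-sensitive chromanol is handled under argon.

## Compound list

1 | methylhydroquinone (2-methylbenzene-1,4-diol) | Cc1cc(O)ccc1O | starting material
2 | triisopropylsilyl chloride | CC(C)[Si](Cl)(C(C)C)C(C)C | starting material
3 | 2-methyl-4-[(triisopropylsilyl)oxy]phenol | Cc1cc(O[Si](C(C)C)(C(C)C)C(C)C)ccc1O | intermediate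
4 | paraformaldehyde (formaldehyde) | C=O | starting material
5 | 2-hydroxy-3-methyl-5-[(triisopropylsilyl)oxy]benzaldehyde | Cc1cc(O[Si](C(C)C)(C(C)C)C(C)C)cc(C=O)c1O | intermediate
6 | methyltriphenylphosphonium bromide | C[P+](c1ccccc1)(c1ccccc1)c1ccccc1.[Br-] | starting material
7 | 2-ethenyl-6-methyl-4-[(triisopropylsilyl)oxy]phenol | Cc1cc(O[Si](C(C)C)(C(C)C)C(C)C)cc(C=C)c1O | intermediate
8 | but-2-yn-1-ol | CC#CCO | starting material
9 | iodine | II | starting material
10 | (Z)-3-iodobut-2-en-1-ol | C/C(I)=C/CO | intermediate
11 | 2-[(3Z)-5-hydroxy-3-methylpent-3-en-1-yl]-6-methyl-4-[(triisopropylsilyl)oxy]phenol | Cc1cc(O[Si](C(C)C)(C(C)C)C(C)C)cc(CC/C(C)=C\CO)c1O | intermediate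
12 | methyl chloroformate | COC(=O)Cl | starting material
13 | (2Z)-5-{2-hydroxy-3-methyl-5-[(triisopropylsilyl)oxy]phenyl}-3-methylpent-2-en-1-yl methyl carbonate | Cc1cc(O[Si](C(C)C)(C(C)C)C(C)C)cc(CC/C(C)=C\COC(=O)OC)c1O | intermediate
14 | (2S)-2-ethenyl-2,8-dimethyl-6-[(triisopropylsilyl)oxy]chromane | C=C[C@]1(C)CCc2cc(O[Si](C(C)C)(C(C)C)C(C)C)cc(C)c2O1 | intermediate
15 | pent-4-yn-1-ol | C#CCCCO | starting material
16 | trimethylaluminium | C[Al](C)C | starting material
17 | (4E)-5-iodo-4-methylpent-4-en-1-ol | OCCC/C(C)=C/I | intermediate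
18 | (4E)-5-iodo-4-methylpent-4-enal | O=CCC/C(C)=C/I | intermediate
19 | 2-(triphenylphosphoranylidene)propanal | CC(C=O)=P(c1ccccc1)(c1ccccc1)c1ccccc1 | starting material
20 | (2E,6E)-7-iodo-2,6-dimethylhepta-2,6-dienal | O=C/C(C)=C/CC/C(C)=C/I | intermediate
21 | prenol (3-methylbut-2-en-1-ol) | CC(C)=CCO | starting material
22 | methyl 3-methylbut-2-en-1-yl carbonate | CC(C)=CCOC(=O)OC | intermediate
23 | bis(pinacolato)diboron | CC1(C)OB(OC1(C)C)B1OC(C)(C)C(C)(C)O1 | starting material
24 | 4,4,5,5-tetramethyl-2-(2-methylbut-3-en-2-yl)-1,3,2-dioxaborolane | C=CC(C)(C)B1OC(C)(C)C(C)(C)O1 | intermediate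
25 | (5R,6E,10E)-11-iodo-2,6,10-trimethylundeca-2,6,10-trien-5-ol | CC(C)=CC[C@@H](O)/C(C)=C/CC/C(C)=C/I | intermediate
26 | tert-butyldimethylsilyl chloride | CC(C)(C)[Si](C)(C)Cl | starting material
27 | tert-butyl{[(5R,6E,10E)-11-iodo-2,6,10-trimethylundeca-2,6,10-trien-5-yl]oxy}dimethylsilane | CC(C)=CC[C@@H](O[Si](C)(C)C(C)(C)C)/C(C)=C/CC/C(C)=C/I | intermediate
28 | {[(2R)-2-[(3E,7E,9R)-9-[(tert-butyldimethylsilyl)oxy]-4,8,12-trimethyltrideca-3,7,11-trien-1-yl]-2,8-dimethylchroman-6-yl]oxy}triisopropylsilane | CC(C)=CC[C@@H](O[Si](C)(C)C(C)(C)C)/C(C)=C/CC/C(C)=C/CC[C@]1(C)CCc2cc(O[Si](C(C)C)(C(C)C)C(C)C)cc(C)c2O1 | intermediate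
29 | sargachromanol C, (2R)-2-[(3E,7E,9R)-9-hydroxy-4,8,12-trimethyltrideca-3,7,11-trien-1-yl]-2,8-dimethylchroman-6-ol | CC(C)=CC[C@@H](O)/C(C)=C/CC/C(C)=C/CC[C@]1(C)CCc2cc(O)cc(C)c2O1 | target

## Summary

**Total step count:** 16

**Longest linear sequence:** 8 steps (1 → 3 → 5 → 7 → 11 → 13 → 14 → 28 → 29; steps 1, 2, 3, 5, 6, 7, 15, 16)

**Three steps most likely to fail**

1. **Step 13 (proposed new CPA-catalysed linear prenylboration).** Risks are sluggish transfer from the hindered tertiary boronate, protodeboronation of 24, and modest ee on an α-branched enal. Fallback (known chemistry): Brown asymmetric allylation of enal 20 with the Re-face-selective (+)-Ipc2B(allyl) to give the (R)-homoallylic alcohol, then cross-metathesis of the terminal alkene with 2-methyl-2-butene (Grubbs II) to install the prenyl terminus, rejoining the route at 25.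

2. **Step 7 (asymmetric allylic etherification setting the quaternary C2).** Risks are the ee and the sense of induction for this substitution pattern. Fallback: switch to an enantioselective Pd(II) Wacker-type cyclisation/methoxycarbonylation (BOXAX-type ligand, benzoquinone, CO/MeOH) of the 2-(3-methylbut-3-enyl)phenol. That phenol comes from 5 by acetonyl Wittig, hydrogenation and methylenation. The resulting chroman-2-ylacetate is reduced and converted to 2-(2-iodoethyl)chroman, which is coupled to 27 via its alkyl-9-BBN ate complex.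

3. **Step 15 (late-stage B-alkyl Suzuki of a neopentyl-type borane).** Risks are slow hydroboration or transmetalation next to the quaternary centre and competing loss of iodide from 27. Fallback: move the union to C1'–C2'. The chroman-2-ylmethyl triflate (from 14 by ozonolysis, NaBH4, Tf2O) is alkylated with a lithiated (E,E)-allylic phenyl sulfone chain, which is built from 8-oxogeranyl acetate using the same C9' chemistry. Pd-catalysed reductive desulfonylation (LiEt3BH) and desilylation then complete the synthesis.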